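At 5.0 min the flask is read for how much the catalyst has turned over before the partner gives out.

starting material 0.50 mM; partner 0.750 mM; free catalyst 1.0 µM; time 5.0 min

    starting material + free catalyst → catalyst intermediate A (k1 = 23100 M⁻¹ s⁻¹)
    partner + catalyst intermediate A ⇌ catalyst intermediate B (K2 = 1140 M⁻¹, k2 = 7.12 × 10⁵ M⁻¹ s⁻¹)
    catalyst intermediate B → catalyst intermediate C (k3 = 1480 s⁻¹)
    catalyst intermediate C ⇌ free catalyst + target (K4 = 0.0014 M, k4 = 12.7 s⁻¹)
    partner → decomposed reagent (k5 = 0.0180 s⁻¹)
    target → over-reaction product (k6 = 0.00121 s⁻¹)

1. part of the starting material gone at 5.0 min
2. the target standing at 5.0 min, as a percentage of the starting material charged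

One turn of the flask's catalyst costs 0.0866 s in step 1 at the full charge of starting material and 0.0787 s in step 4. Steps 2 and 3 take far less, 0.00187 s and 6.76 × 10⁻⁴ s, so the turnover rate per catalyst is 6.05 s⁻¹. Per unit of its charge, the partner loses 0.0180 s⁻¹ to step 5 and, at the start, 0.00807 s⁻¹ to turnover. With both drains running, this reckoning takes it to zero at 65.2 s. Turnover rate, catalyst and that time, over the charge of starting material, come to 78.8 %, the turnover budget: the fraction of the starting material the catalyst can turn before the partner stops it. Target formed at the midpoint of that stretch then decays by step 6, which leaves 57.0 %. Both figures of this reckoning take step 1 at the full charge.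

The forecast gives 69 % (64 % to 74 %) and 50 % (46 % to 54 %), a conversion lower than this reckoning: “the partner runs out at around 90–100 s and conversion stalls near 70%”.

The flask gives 69.1 % and 50.1 %. At 5.00 min the flask's partner, the limiting reagent, stands at 0 % against 30.9 % of the starting material, and catalyst intermediate A holds 100 % of the catalyst.

The budget of 78.8 % stands 9.7 percentage points above the flask's conversion, and at 0.500 min the starting material is already down to 68.9 %. The neighbour flask, charged with 2.5 × 10⁻⁴ mM of free catalyst, keeps the same turnover rate in this reckoning, which takes its partner to zero at 128 s. A quarter of the catalyst thus gets a budget of 38.6 %, smaller than the 78.8 % of the first flask. At 5.00 min the neighbour flask shows 34.2 % conversion and 25.8 % target, with the partner at 0 % and the starting material at 65.8 %.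

The numbers of this flask were set for the occasion; the run is a simulation.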